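## Analysis of the target

Compound 20 is a biflavone built from two acacetin (1) units. Each unit is a 5,7-dihydroxy-2-(4-methoxyphenyl)chromen-4-one with a benzo ring A, a 4-pyranone ring C and an anisyl ring B. Unit 1 is joined through C6 of its ring A and unit 2 through C8 of its ring A, so the core is the unsymmetrical 6,8''-linked biaryl. There is no stereocentre. The only stereo element is the C6–C8'' axis, which carries four ortho substituents (O5 and O7 of unit 1, O7 and the C8a–O1 oxygen of unit 2). The sensitive groups are four phenols (two chelated to C4=O), two anisyl methyl ethers that must outlive every deprotection, and two pyranones. The pyranones open with strong hydroxide and, under strong acid, can reclose through the other ortho oxygen (Wessely–Moser isomerisation), which would exchange 6- and 8-linkage. The difficulty is twofold: an aryl–aryl bond between two electron-rich, fully ortho-flanked carbons, and the need to fix which ring position of each unit carries that bond. The strategy rests on ring A of unit 1: its C5, C7 and C8a carry oxygen in a 1,3,5 pattern and C6, between two of them, carries unit 2. This is the folding pattern of a 3,5-dioxohexanoate whose C6 hangs on C8 of unit 2, so the ring can be grown by a Claisen cyclisation and no arene–arene coupling is needed. The new ring is symmetric about the bond to unit 2, so the ring-forming step has no regiochemical choice. The choices lie in the allyl shift to C8 of unit 2 and in the direction of the last pyranone closure.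

## Retrosynthetic reasoning

20 ⇒ 19. The two phenols of unit 2 are unmasked last. Benzyl ethers are chosen because hydrogenolysis touches neither the anisyl methyl ethers nor the pyranones, and because they are stable to base and to heat.

19 ⇒ 16 + 17. The O1–C2 and C4–C4a bonds of the unit 1 pyranone are cut. This leaves the triphenol 16, whose two free ring carbons are equivalent, so C-acylation by the keto ester 17 cannot go to a wrong carbon. The forward reaction must close the pyranone through the hydroxyl para to the biaryl carbon (6-linkage), not through a hydroxyl beside the axis (8-linkage). It must also run without acid so that unit 2 is not isomerised.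

16 ⇒ 15 (key disconnection). The bond between the ring carbon that bears unit 2 and one of its oxygenated neighbours is cut. This reveals an ester carbonyl and a benzylic methylene, that is, the open-chain diketo ester 15. The cut is made inside the new ring and not at the biaryl bond, so the crowded axis exists beforehand as an ordinary C(sp2)–C(sp3) bond. The forward reaction must make the benzylic carbon, not an enolate oxygen, acylate the ester.

15 ⇒ 9 + 13 (through 14). The chain is cut between C4 and C5. The acyl half comes from the arylacetic acid 9 as its chloride 14, and the four-carbon half from the bis(silyl enol ether) 13, a neutral equivalent of the dianion of 10. A neutral nucleophile is preferred because 14 has acidic benzylic hydrogens that a strongly basic enolate would remove.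

13 ⇒ 12 ⇒ 10 + 11. The diene is reached by two successive silylations of 10 with 11, first at the ketone oxygen and then, after γ-deprotonation, at the ester oxygen.

9 ⇒ 8 ⇒ 6. The acid is traced to the aldehyde 8 and then to the terminal alkene 6 by oxidative cleavage. The allyl group thus serves as a masked carboxymethyl group, and the carbon that becomes C6 of unit 1 is its benzylic CH2.

6 ⇒ 4 + 5, 4 ⇒ 3, 3 ⇒ 1 + 2. The benzyl ethers are removed, then the C8–CH2 bond is cut as the retron of an aromatic Claisen rearrangement of the 7-O-allyl ether 3, which comes from 1 and 2. The bond that later becomes the biaryl axis is therefore made intramolecularly from O7. The forward reaction must place the allyl group on C8 and not on C6.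

## Alternatives that were turned down

Alternative 1: Ring A of unit 2 is taken apart at three bonds. Four of its carbons come from 3-(benzyloxy)cyclobut-2-en-1-one A2 and two from the siloxyalkyne A3, which already carries the protected ring A of unit 1. In the forward direction, heating opens A2 to a vinylketene, which adds [2+2] to the electron-rich triple bond of A3. The resulting vinylcyclobutenone opens to a dienylketene, and 6π electrocyclisation followed by tautomerisation gives phenol A1 (Danheiser benzannulation). In its favour, the hindered aryl–aryl bond is again not made by coupling, and the substitution pattern of the new ring follows from the mechanism. Above all, the oxygens of A1 are differentiated as free hydroxyl, silyl ether, benzyl ethers and acetal. Both pyranones could therefore be annulated in a fixed direction, and on this point it is stronger than the chosen route, which relies on steric bias in step 10. Against it, A1 contains neither pyranone nor anisyl ring, so two full flavone annulations and several kinds of deprotection still follow. A3 needs several steps from a protected triphenol and is sensitive to hydrolysis, and its two ortho benzyloxy groups crowd the [2+2] step. The chosen strategy takes unit 2 complete from 1 and builds only one carbocycle and one pyranone, in eleven steps. It gives up some regiochemical certainty at the end for a much shorter route.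

Alternative 2: The C2=C3 double bonds of both pyranones are cut. The precursor is the biaryl bis(ylide) A5, which carries on each ring a phosphoranylidene-acetyl group and a 4-methoxybenzoate on the neighbouring oxygen. In the forward direction each ylide carbon adds to the adjacent ester carbonyl in a hot aromatic solvent. Loss of phosphine oxide closes the pyranone, twice, to give the tetrabenzyl ether A4, and one hydrogenolysis would finish. In its favour, the conditions are neutral, both rings C form in one operation, and the direction of each closure is fixed by which oxygen carries the ester. In mildness and in certainty of the pyranone closure it is better than step 10 of the chosen route. Against it, every difficulty is moved into A5. Its tetra-ortho-substituted bond between two different electron-rich rings must be made by a hindered cross-coupling. Each ring also needs an acyl group, one aroylated oxygen and two benzylated oxygens in defined positions, so the 6- versus 8-linkage question returns as a problem of telling apart similar phenols. The ester carbonyls next to the axis are shielded as well. The chosen strategy never couples two arenes and starts from the intact flavone 1, whereas the synthesis of A5 alone would probably be longer than the whole chosen route.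

Alternative 3: The C8–C8a and C4a–C5 bonds of unit 2 are cut. Ring A of unit 2 is built from the aryl-substituted bis(silyloxy)diene A7 and the C5–C6 double bond of the bromopyranone A8. In the forward direction a [4+2] addition, or its stepwise Michael–Claisen equivalent, is followed by loss of hydrogen halide and of an alcohol, and gives A6. In its favour, the route is convergent, rings B and C of unit 2 arrive ready-made, and the chemistry of the parent diene 13 with acceptors is well known. The free hydroxyls of unit 2 and the benzyl ethers on the other ring also keep the two halves distinct. Against it, the diene terminus that must bond to C6 of A8 carries an aryl group with two ortho benzyloxy substituents, so the bond forms at the most hindered carbon in an intermolecular step. 4-Pyranones are reluctant acceptors, and the geometry of the aryl-substituted diene must be controlled. After A6, the unit 1 pyranone must still be closed on a triphenol, with the same directional question as in step 10 and with the hydroxyls of unit 2 unprotected. The step count would be similar, but the key bond formation is less secure than the intramolecular, regiochemically degenerate and aromatisation-driven closure of step 9.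

Key step: step 9

Assumption: the target is drawn without a descriptor for the C6–C8'' axis, so 20 is planned as the racemic mixture of atropisomers.

## Route

Step 1
Reactants: 1 acacetin (5,7-dihydroxy-2-(4-methoxyphenyl)chromen-4-one); 2 allyl bromide
Product: 3 5-hydroxy-2-(4-methoxyphenyl)-7-(prop-2-en-1-yloxy)chromen-4-one
Conditions: 2 (1.05 equiv), K2CO3, acetone, reflux
Reagents that add atoms: allyl bromide (2), C=CCBr
Why: Williamson etherification; the 7-hydroxyl is the acidic, free phenol, whereas the 5-hydroxyl is held in a hydrogen bond to C4=O and does not react with a weak base and one equivalent of halide.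

Step 2
Reactants: 3 5-hydroxy-2-(4-methoxyphenyl)-7-(prop-2-en-1-yloxy)chromen-4-one
Product: 4 5,7-dihydroxy-2-(4-methoxyphenyl)-8-(prop-2-en-1-yl)chromen-4-one
Conditions: PhNEt2, 200 °C, Ar
Reagents that add atoms: none
Why: Aromatic Claisen rearrangement; the [3,3] shift from O7 should deliver the allyl group mainly to C8, the ortho position favoured in 7-allyloxy benzopyranones by the higher double-bond character of C7–C8, and tautomerisation restores the phenol. The C6 isomer, favoured to some extent by the chelated 5-hydroxyl, is expected as the minor product and is removed by chromatography.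

Step 3
Reactants: 4 5,7-dihydroxy-2-(4-methoxyphenyl)-8-(prop-2-en-1-yl)chromen-4-one; 5 benzyl bromide
Product: 6 5,7-bis(benzyloxy)-2-(4-methoxyphenyl)-8-(prop-2-en-1-yl)chromen-4-one
Conditions: 5 (3 equiv), K2CO3, n-Bu4NI (cat.), DMF, 70 °C
Reagents that add atoms: benzyl bromide (5), BrCc1ccccc1
Why: Williamson etherification of both phenols; the chelated 5-hydroxyl needs the polar aprotic solvent, heat and iodide catalysis, and carbonate is too weak to isomerise the allyl group.

Step 4
Reactants: 6 5,7-bis(benzyloxy)-2-(4-methoxyphenyl)-8-(prop-2-en-1-yl)chromen-4-one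
Product: 8 2-[5,7-bis(benzyloxy)-2-(4-methoxyphenyl)-4-oxochromen-8-yl]acetaldehyde, via diol 7 (not isolated)
Conditions: OsO4 (2 mol %), NaIO4 (4 equiv), 2,6-lutidine, dioxane/H2O, 20 °C
Reagents that add atoms: osmium tetroxide, O=[Os](=O)(=O)=O; sodium periodate (terminal oxidant), [Na+].[O-][I](=O)(=O)=O
Why: Lemieux–Johnson cleavage; OsO4 dihydroxylates the electron-rich monosubstituted alkene far faster than the electron-poor C2=C3 bond of the pyranone, and NaIO4 cleaves diol 7 and reoxidises osmium. The aldehyde is used at once because arylacetaldehydes enolise and autoxidise.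

Step 5
Reactants: 8 2-[5,7-bis(benzyloxy)-2-(4-methoxyphenyl)-4-oxochromen-8-yl]acetaldehyde
Product: 9 2-[5,7-bis(benzyloxy)-2-(4-methoxyphenyl)-4-oxochromen-8-yl]acetic acid
Conditions: NaClO2, NaH2PO4, 2-methyl-2-butene, t-BuOH/THF/H2O, 0 to 20 °C
Reagents that add atoms: sodium chlorite, [Na+].[O-]Cl=O
Why: Pinnick oxidation; chlorous acid oxidises the aldehyde under buffered conditions without enolisation, and 2-methyl-2-butene traps the hypochlorous acid that would otherwise chlorinate the electron-rich rings.

Step 6
Reactants: 10 methyl acetoacetate; 11 chlorotrimethylsilane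
Product: 12 methyl 3-(trimethylsilyloxy)but-2-enoate (mixture of double-bond isomers, geometry without consequence)
Conditions: 11, NEt3, hexane, 20 °C; distillation
Reagents that add atoms: chlorotrimethylsilane (11), C[Si](C)(C)Cl
Why: O-silylation of the enol of a β-keto ester with an amine base, the standard first stage in the preparation of 1,3-bis(silyl enol ethers).

Step 7
Reactants: 12 methyl 3-(trimethylsilyloxy)but-2-enoate; 11 chlorotrimethylsilane
Product: 13 1-methoxy-1,3-bis(trimethylsilyloxy)buta-1,3-diene
Conditions: LiN(i-Pr)2, THF, −78 °C; 11, −78 to 0 °C; distillation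
Reagents that add atoms: chlorotrimethylsilane (11), C[Si](C)(C)Cl
Why: γ-Deprotonation of the vinylogous ester gives the extended enolate, which is silylated on the ester oxygen to the silyl ketene acetal; this is the known second stage to the bis(silyl enol ether) of an acetoacetate.

Step 8
Reactants: 9 2-[5,7-bis(benzyloxy)-2-(4-methoxyphenyl)-4-oxochromen-8-yl]acetic acid; 13 1-methoxy-1,3-bis(trimethylsilyloxy)buta-1,3-diene
Product: 15 methyl 6-[5,7-bis(benzyloxy)-2-(4-methoxyphenyl)-4-oxochromen-8-yl]-3,5-dioxohexanoate, via acid chloride 14 (not isolated)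
Conditions: 1-chloro-N,N,2-trimethylprop-1-en-1-amine, CH2Cl2, 0 to 20 °C; then 13 (1.5 equiv), −78 to 20 °C; aqueous NH4Cl
Reagents that add atoms: 1-methoxy-1,3-bis(trimethylsilyloxy)buta-1,3-diene (13), COC(O[Si](C)(C)C)=CC(=C)O[Si](C)(C)C; 1-chloro-N,N,2-trimethylprop-1-en-1-amine (chlorine of 14 only), CC(C)=C(Cl)N(C)C
Why: The chloroenamine makes acid chloride 14 under neutral conditions without HCl. Diene 13 then attacks 14 through its terminal carbon (vinylogous Mukaiyama-type C-acylation of a 1,3-bis(silyl enol ether)), a known route to 3,5-dioxoalkanoates, and aqueous work-up cleaves the remaining silyl ketene acetal. Because no base is present, the acidic benzylic hydrogens of 14 are not removed and no ketene forms.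

Step 9
Reactants: 15 methyl 6-[5,7-bis(benzyloxy)-2-(4-methoxyphenyl)-4-oxochromen-8-yl]-3,5-dioxohexanoate
Product: 16 5,7-bis(benzyloxy)-2-(4-methoxyphenyl)-8-(2,4,6-trihydroxyphenyl)chromen-4-one
Conditions: Mg(OMe)2 (6 equiv), MeOH (0.01 M), reflux, Ar; then 1 M HCl, 0 °C
Reagents that add atoms: none
Why: Mg(OMe)2 turns 15 into a chelated polyenolate; proton exchange in methanol gives access to the enolate of the C5 ketone toward C6, whose benzylic carbon, acidified by the ketone and the aryl group, adds to the magnesium-bound ester carbonyl, and loss of methoxide gives a 2-arylcyclohexane-1,3,5-trione that tautomerises at once to the triphenol 16. This is a Claisen (Dieckmann-type) condensation, the known reaction type by which 3,5-dioxoalkanoates are converted into phloroglucinols. The ring closes in the 6-(enolendo)-exo-trig mode, which the Baldwin rules favour. No stereocentre forms, and because the new ring is symmetric about the bond to unit 2 no stereogenic axis forms either. No other carbocycle is possible, since attack of C2 or C4 on a carbonyl would give a four-membered ring. The one competing closure is O-acylation by the C5 enolate oxygen to a 4-hydroxy-2-pyranone; in methanol with methoxide this lactone reopens to 15, whereas the carbocycle leaves the equilibrium by aromatisation and phenoxide formation, so the material should funnel to 16. High dilution suppresses intermolecular condensation. The benzyl ethers, the anisyl ether and the pyranone of unit 2 are stable to the weakly basic magnesium alkoxide.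

Step 10
Reactants: 16 5,7-bis(benzyloxy)-2-(4-methoxyphenyl)-8-(2,4,6-trihydroxyphenyl)chromen-4-one; 17 ethyl 4-methoxybenzoylacetate
Product: 19 6-[5,7-bis(benzyloxy)-2-(4-methoxyphenyl)-4-oxochromen-8-yl]-5,7-dihydroxy-2-(4-methoxyphenyl)chromen-4-one, via diketone 18 (not isolated)
Conditions: 17 (3 equiv), Ph2O, 240 °C, Ar, volatiles distilled off
Reagents that add atoms: ethyl 4-methoxybenzoylacetate (17), CCOC(=O)CC(=O)c1ccc(OC)cc1
Why: Mentzer pyranone synthesis; the hot β-keto ester (through its aroylketene) C-acylates one of the two equivalent free ring carbons of the triphenol to give diketone 18, and cyclodehydration closes the pyranone. Closure through the unhindered hydroxyl para to the biaryl carbon, and not through the hydroxyl beside the axis, should make unit 1 the 6-linked flavone; no acid is present, so Wessely–Moser isomerisation is not expected. The C6–C8'' axis becomes stereogenic in this step and forms as the racemate.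

Step 11
Reactants: 19 6-[5,7-bis(benzyloxy)-2-(4-methoxyphenyl)-4-oxochromen-8-yl]-5,7-dihydroxy-2-(4-methoxyphenyl)chromen-4-one
Product: 20 6-[5,7-dihydroxy-2-(4-methoxyphenyl)-4-oxochromen-8-yl]-5,7-dihydroxy-2-(4-methoxyphenyl)chromen-4-one (CNP0226117.0)
Conditions: H2 (1 atm), 10% Pd/C, THF/MeOH, 20 °C
Reagents that add atoms: none
Why: Hydrogenolysis of the two benzyl ethers over zerovalent palladium on carbon; the aryl methyl ethers, the phenols and the C2=C3 bonds of the pyranones (vinylogous esters) should not be reduced at 1 atm and 20 °C.

## Compound list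

1 | acacetin, 5,7-dihydroxy-2-(4-methoxyphenyl)chromen-4-one | COc1ccc(-c2cc(=O)c3c(O)cc(O)cc3o2)cc1 | starting material
2 | allyl bromide | C=CCBr | starting material
3 | 5-hydroxy-2-(4-methoxyphenyl)-7-(prop-2-en-1-yloxy)chromen-4-one | COc1ccc(-c2cc(=O)c3c(O)cc(OCC=C)cc3o2)cc1 | intermediate
4 | 5,7-dihydroxy-2-(4-methoxyphenyl)-8-(prop-2-en-1-yl)chromen-4-one | COc1ccc(-c2cc(=O)c3c(O)cc(O)c(CC=C)c3o2)cc1 | intermediate
5 | benzyl bromide | BrCc1ccccc1 | starting material
6 | 5,7-bis(benzyloxy)-2-(4-methoxyphenyl)-8-(prop-2-en-1-yl)chromen-4-one | COc1ccc(-c2cc(=O)c3c(OCc4ccccc4)cc(OCc4ccccc4)c(CC=C)c3o2)cc1 | intermediate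
7 | 5,7-bis(benzyloxy)-8-(2,3-dihydroxypropyl)-2-(4-methoxyphenyl)chromen-4-one (racemic) | COc1ccc(-c2cc(=O)c3c(OCc4ccccc4)cc(OCc4ccccc4)c(CC(O)CO)c3o2)cc1 | intermediate (not isolated)
8 | 2-[5,7-bis(benzyloxy)-2-(4-methoxyphenyl)-4-oxochromen-8-yl]acetaldehyde | COc1ccc(-c2cc(=O)c3c(OCc4ccccc4)cc(OCc4ccccc4)c(CC=O)c3o2)cc1 | intermediate
9 | 2-[5,7-bis(benzyloxy)-2-(4-methoxyphenyl)-4-oxochromen-8-yl]acetic acid | COc1ccc(-c2cc(=O)c3c(OCc4ccccc4)cc(OCc4ccccc4)c(CC(=O)O)c3o2)cc1 | intermediate
10 | methyl acetoacetate | COC(=O)CC(C)=O | starting material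
11 | chlorotrimethylsilane | C[Si](C)(C)Cl | starting material
12 | methyl 3-(trimethylsilyloxy)but-2-enoate (mixture of double-bond isomers) | COC(=O)C=C(C)O[Si](C)(C)C | intermediate
13 | 1-methoxy-1,3-bis(trimethylsilyloxy)buta-1,3-diene | COC(O[Si](C)(C)C)=CC(=C)O[Si](C)(C)C | intermediate
14 | 2-[5,7-bis(benzyloxy)-2-(4-methoxyphenyl)-4-oxochromen-8-yl]acetyl chloride | COc1ccc(-c2cc(=O)c3c(OCc4ccccc4)cc(OCc4ccccc4)c(CC(=O)Cl)c3o2)cc1 | intermediate (not isolated)
15 | methyl 6-[5,7-bis(benzyloxy)-2-(4-methoxyphenyl)-4-oxochromen-8-yl]-3,5-dioxohexanoate | COC(=O)CC(=O)CC(=O)Cc1c(OCc2ccccc2)cc(OCc2ccccc2)c2c(=O)cc(-c3ccc(OC)cc3)oc12 | intermediate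
16 | 5,7-bis(benzyloxy)-2-(4-methoxyphenyl)-8-(2,4,6-trihydroxyphenyl)chromen-4-one | Oc1cc(O)c(-c2c(OCc3ccccc3)cc(OCc3ccccc3)c3c(=O)cc(-c4ccc(OC)cc4)oc23)c(O)c1 | intermediate
17 | ethyl 4-methoxybenzoylacetate | CCOC(=O)CC(=O)c1ccc(OC)cc1 | starting material
18 | 1-{3-[5,7-bis(benzyloxy)-2-(4-methoxyphenyl)-4-oxochromen-8-yl]-2,4,6-trihydroxyphenyl}-3-(4-methoxyphenyl)propane-1,3-dione | COc1ccc(C(=O)CC(=O)c2c(O)cc(O)c(-c3c(OCc4ccccc4)cc(OCc4ccccc4)c4c(=O)cc(-c5ccc(OC)cc5)oc34)c2O)cc1 | intermediate (not isolated)
19 | 6-[5,7-bis(benzyloxy)-2-(4-methoxyphenyl)-4-oxochromen-8-yl]-5,7-dihydroxy-2-(4-methoxyphenyl)chromen-4-one (racemic axis) | COc1ccc(-c2cc(=O)c3c(O)c(-c4c(OCc5ccccc5)cc(OCc5ccccc5)c5c(=O)cc(-c6ccc(OC)cc6)oc45)c(O)cc3o2)cc1 | intermediate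
20 | 6-[5,7-dihydroxy-2-(4-methoxyphenyl)-4-oxochromen-8-yl]-5,7-dihydroxy-2-(4-methoxyphenyl)chromen-4-one (CNP0226117.0, racemic axis) | COc1ccc(-c2cc(=O)c3c(O)c(-c4c(O)cc(O)c5c(=O)cc(-c6ccc(OC)cc6)oc45)c(O)cc3o2)cc1 | target

## Step count and least certain steps

Total step count: 11. Longest linear sequence: 9 steps (steps 1 to 5 and 8 to 11, from 1); steps 6 and 7 form a two-step side branch to 13.

Step 9 (key step). Lactonisation through the enolate oxygen may outrun C-acylation and the lactone may reopen too slowly. Alternatively the chelated bis-enolate may not ionise at the benzylic carbon, so that long heating ends in retro-Claisen methanolysis of the chain. The fallback makes the aryl–aryl bond by cross-coupling and sets out from 1.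
- Exhaustive benzylation (benzyl bromide, K2CO3, DMF, 70 °C) would give 5,7-bis(benzyloxy)-2-(4-methoxyphenyl)chromen-4-one F1.
- Iodination with I2 and CF3CO2Ag, which attacks C8 in 5,7-dialkoxyflavones, would give 5,7-bis(benzyloxy)-8-iodo-2-(4-methoxyphenyl)chromen-4-one F2.
- Separately, phloroglucinol with chloromethyl methyl ether and i-Pr2NEt would give 1,3,5-tris(methoxymethoxy)benzene F3. Lithiation between two acetal oxygens (n-BuLi, THF) and quenching with B(OMe)3 would give [2,4,6-tris(methoxymethoxy)phenyl]boronic acid F4.
- Suzuki–Miyaura coupling of F2 with F4 (Pd(OAc)2, 2-dicyclohexylphosphino-2',6'-dimethoxybiphenyl, K3PO4, toluene/water, 100 °C) would give 5,7-bis(benzyloxy)-2-(4-methoxyphenyl)-8-[2,4,6-tris(methoxymethoxy)phenyl]chromen-4-one F5.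
- Dilute HCl in methanol would remove the three acetals and return the route at 16.

Step 10. Cyclodehydration of diketone 18 may go partly through the hindered hydroxyl beside the axis, which would make unit 1 8-linked. At 240 °C benzyl migration or decomposition may also set in. The fallback sets out from 16 and forms the O1–C2 bond first, in an intermolecular step where the hindered hydroxyls are discriminated more strongly.
- Conjugate addition of the para hydroxyl to ethyl 3-(4-methoxyphenyl)prop-2-ynoate (K2CO3, DMF, 60 °C, Ar) would give ethyl 3-{4-[5,7-bis(benzyloxy)-2-(4-methoxyphenyl)-4-oxochromen-8-yl]-3,5-dihydroxyphenoxy}-3-(4-methoxyphenyl)prop-2-enoate F9.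
- Saponification with LiOH would give 3-{4-[5,7-bis(benzyloxy)-2-(4-methoxyphenyl)-4-oxochromen-8-yl]-3,5-dihydroxyphenoxy}-3-(4-methoxyphenyl)prop-2-enoic acid F10.
- Intramolecular Friedel–Crafts acylation through the mixed anhydride (trifluoroacetic anhydride, CH2Cl2, 0 °C, then aqueous NaHCO3/methanol to cleave phenol trifluoroacetates) onto either of the two equivalent ring carbons would return the route at 19. The double-bond geometry of F9 and F10 is without consequence, since the acidic cyclisation equilibrates it.

Step 2. The [3,3] shift may go in part to C6, which the chelated 5-hydroxyl activates, and the two allyl isomers may be hard to separate. The ortho-allylphenol may also close to a dihydrofuran at 200 °C. The fallback inverts the order of protection and rearrangement so that no chelated hydroxyl is present, and sets out from 3.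
- Benzylation of the 5-hydroxyl (benzyl bromide, K2CO3, n-Bu4NI, DMF, 70 °C) would give 5-(benzyloxy)-2-(4-methoxyphenyl)-7-(prop-2-en-1-yloxy)chromen-4-one F6.
- Claisen rearrangement (PhNEt2, 200 °C), directed to C8 by the bond fixation of the 7-alkoxy benzopyranone alone, would give 5-(benzyloxy)-7-hydroxy-2-(4-methoxyphenyl)-8-(prop-2-en-1-yl)chromen-4-one F7.
- Benzylation of the 7-hydroxyl would return the route at 6.

Step 8. Acid chloride 14 may be attacked by the neighbouring benzyloxy oxygen (loss of the benzyl group and lactone formation) or may ionise to a ketene before the slow uncatalysed C-acylation takes place. Acylation at the central carbon of 13 is a further possibility. The fallback uses the aldehyde oxidation level and sets out from 8.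
- Vinylogous Mukaiyama aldol addition of 13 (BF3·OEt2, CH2Cl2, −78 °C) would give methyl 6-[5,7-bis(benzyloxy)-2-(4-methoxyphenyl)-4-oxochromen-8-yl]-5-hydroxy-3-oxohexanoate F8 as the racemate.
- Oxidation of the secondary alcohol with Dess–Martin periodinane would return the route at 15.

## Further compounds

F1 | step 9 | 5,7-bis(benzyloxy)-2-(4-methoxyphenyl)chromen-4-one | COc1ccc(-c2cc(=O)c3c(OCc4ccccc4)cc(OCc4ccccc4)cc3o2)cc1
F2 | step 9 | 5,7-bis(benzyloxy)-8-iodo-2-(4-methoxyphenyl)chromen-4-one | COc1ccc(-c2cc(=O)c3c(OCc4ccccc4)cc(OCc4ccccc4)c(I)c3o2)cc1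
F3 | step 9 | 1,3,5-tris(methoxymethoxy)benzene | COCOc1cc(OCOC)cc(OCOC)c1
F4 | step 9 | [2,4,6-tris(methoxymethoxy)phenyl]boronic acid | COCOc1cc(OCOC)c(B(O)O)c(OCOC)c1
F5 | step 9 | 5,7-bis(benzyloxy)-2-(4-methoxyphenyl)-8-[2,4,6-tris(methoxymethoxy)phenyl]chromen-4-one | COCOc1cc(OCOC)c(-c2c(OCc3ccccc3)cc(OCc3ccccc3)c3c(=O)cc(-c4ccc(OC)cc4)oc23)c(OCOC)c1
F6 | step 2 | 5-(benzyloxy)-2-(4-methoxyphenyl)-7-(prop-2-en-1-yloxy)chromen-4-one | COc1ccc(-c2cc(=O)c3c(OCc4ccccc4)cc(OCC=C)cc3o2)cc1
F7 | step 2 | 5-(benzyloxy)-7-hydroxy-2-(4-methoxyphenyl)-8-(prop-2-en-1-yl)chromen-4-one | COc1ccc(-c2cc(=O)c3c(OCc4ccccc4)cc(O)c(CC=C)c3o2)cc1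
F8 | step 8 | methyl 6-[5,7-bis(benzyloxy)-2-(4-methoxyphenyl)-4-oxochromen-8-yl]-5-hydroxy-3-oxohexanoate (racemic) | COC(=O)CC(=O)CC(O)Cc1c(OCc2ccccc2)cc(OCc2ccccc2)c2c(=O)cc(-c3ccc(OC)cc3)oc12
F9 | step 10 | ethyl 3-{4-[5,7-bis(benzyloxy)-2-(4-methoxyphenyl)-4-oxochromen-8-yl]-3,5-dihydroxyphenoxy}-3-(4-methoxyphenyl)prop-2-enoate | CCOC(=O)C=C(Oc1cc(O)c(-c2c(OCc3ccccc3)cc(OCc3ccccc3)c3c(=O)cc(-c4ccc(OC)cc4)oc23)c(O)c1)c1ccc(OC)cc1
F10 | step 10 | 3-{4-[5,7-bis(benzyloxy)-2-(4-methoxyphenyl)-4-oxochromen-8-yl]-3,5-dihydroxyphenoxy}-3-(4-methoxyphenyl)prop-2-enoic acid | OC(=O)C=C(Oc1cc(O)c(-c2c(OCc3ccccc3)cc(OCc3ccccc3)c3c(=O)cc(-c4ccc(OC)cc4)oc23)c(O)c1)c1ccc(OC)cc1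
A1 | alternative 1 | 5-(benzyloxy)-2-[2,6-bis(benzyloxy)-4-(methoxymethoxy)phenyl]-3-(triisopropylsilyloxy)phenol | Oc1cc(OCc2ccccc2)cc(O[Si](C(C)C)(C(C)C)C(C)C)c1-c1c(OCc2ccccc2)cc(OCOC)cc1OCc1ccccc1
A2 | alternative 1 | 3-(benzyloxy)cyclobut-2-en-1-one | O=C1CC(OCc2ccccc2)=C1
A3 | alternative 1 | {[2,6-bis(benzyloxy)-4-(methoxymethoxy)phenyl]ethynyloxy}triisopropylsilane | COCOc1cc(OCc2ccccc2)c(C#CO[Si](C(C)C)(C(C)C)C(C)C)c(OCc2ccccc2)c1
A4 | alternative 2 | 5,7-bis(benzyloxy)-6-[5,7-bis(benzyloxy)-2-(4-methoxyphenyl)-4-oxochromen-8-yl]-2-(4-methoxyphenyl)chromen-4-one | COc1ccc(-c2cc(=O)c3c(OCc4ccccc4)c(-c4c(OCc5ccccc5)cc(OCc5ccccc5)c5c(=O)cc(-c6ccc(OC)cc6)oc45)c(OCc4ccccc4)cc3o2)cc1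
A5 | alternative 2 | 2,4',6,6'-tetrakis(benzyloxy)-3,3'-bis[2-(triphenyl-λ5-phosphanylidene)acetyl]biphenyl-2',4-diyl bis(4-methoxybenzoate) | COc1ccc(C(=O)Oc2cc(OCc3ccccc3)c(-c3c(OCc4ccccc4)cc(OCc4ccccc4)c(C(=O)C=P(c4ccccc4)(c4ccccc4)c4ccccc4)c3OC(=O)c3ccc(OC)cc3)c(OCc3ccccc3)c2C(=O)C=P(c2ccccc2)(c2ccccc2)c2ccccc2)cc1
A6 | alternative 3 | 5,7-dihydroxy-2-(4-methoxyphenyl)-8-[2,4,6-tris(benzyloxy)phenyl]chromen-4-one | COc1ccc(-c2cc(=O)c3c(O)cc(O)c(-c4c(OCc5ccccc5)cc(OCc5ccccc5)cc4OCc4ccccc4)c3o2)cc1
A7 | alternative 3 | 1-methoxy-4-[2,4,6-tris(benzyloxy)phenyl]-1,3-bis(trimethylsilyloxy)buta-1,3-diene | COC(O[Si](C)(C)C)=CC(O[Si](C)(C)C)=Cc1c(OCc2ccccc2)cc(OCc2ccccc2)cc1OCc1ccccc1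
A8 | alternative 3 | 5-bromo-2-(4-methoxyphenyl)pyran-4-one | COc1ccc(-c2cc(=O)c(Br)co2)cc1
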